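**Plan**

- Retrosynthetic cuts, in order: C9–C10 of the ten-membered ring (alkenyl iodide + aldehyde), the lactone O–C6 bond, C7–C11 ([3,3] shift), C5–C6 (alkyne + enal). The C8 ester, C13 and C15 are added as acyl and one-carbon units.
- Enabling feature: the lactone oxygen sits on allylic C6, which is 1,4-related through the C4=C5 olefin to the C15 hydroxyl (O–C6–C5=C4–C15–OH), and C7 next to it carries the C11–C12 carboxyl. This is the pattern of a C4–C15 vinyl oxirane opened in SN2′ fashion by its own γ,δ-unsaturated acid.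
- Forward: aldehyde 8 (C1–C5, C10, C14, C15) + alkyne 10 (C6–C9) → propargylic alcohol → temporary oxirane ring → Z-allylic acetate → Ireland–Claisen acid 17 → γ-lactone (key step) → ten-membered carbocycle by Nozaki–Hiyama–Kishi closure → unmasking.
- Stereochemistry: C8 comes from (R)-glyceraldehyde acetonide. A temporary C5 carbinol (ligand-controlled alkynylation) directs the temporary C4 oxirane carbon. C5 is relayed to C7 by the Claisen shift and C4 to C6 by double inversion at palladium. C9 is set in the macrocyclisation, and the acyl stereocentre comes from (S)-2-methylbutanoic anhydride.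
- Olefin geometry: C1=C10 from α-iodination of an E enal and a retentive chromium coupling; C4=C5 from ionisation of the s-trans vinyl oxirane.

Key step: step 12

Assumption: germacranolide numbering is used (lactone C12(=O)–O–C6, C14 = formyl carbon, C15 = hydroxymethyl carbon); the ProPhenol antipode named in step 7 is taken to give Si-face addition, and its enantiomer is used if the sense proves opposite.

Step 1
Reactants: 1 hex-5-en-1-yl acetate; 2 (E)-but-2-enal
Product: 3 (E)-7-oxohept-5-en-1-yl acetate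
Conditions: 2 (4 equiv), second-generation Hoveyda–Grubbs catalyst RuCl2(H2IMes)(=CH-C6H4-2-OiPr) (3 mol%), CH2Cl2, 40 °C
Reagents that add atoms: none
Why: Olefin cross-metathesis of a terminal alkene with the electron-poor partner crotonaldehyde should favour the cross product and give the E enal under thermodynamic control.

Step 2
Reactants: 3 (E)-7-oxohept-5-en-1-yl acetate
Product: 4 (Z)-6-iodo-7-oxohept-5-en-1-yl acetate
Conditions: I2, K2CO3, DMAP (20 mol%), THF/H2O, rt
Reagents that add atoms: iodine, II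
Why: Amine-catalysed α-iodination of an enal (conjugate addition of DMAP, iodination of the enolate, elimination of DMAP) should give the (Z)-2-iodoenal with iodine cis to the chain, the geometry later carried to C10.

Step 3
Reactants: 4 (Z)-6-iodo-7-oxohept-5-en-1-yl acetate
Product: 6 (Z)-6-iodo-7,7-dimethoxyhept-5-en-1-ol, via acetal acetate 5 (not isolated)
Conditions: HC(OMe)3, p-TsOH (cat.), MeOH, rt; then K2CO3, rt
Reagents that add atoms: trimethyl orthoformate, COC(OC)OC
Why: Acid-catalysed acetalisation masks the C14 aldehyde as a dimethyl acetal that should survive the later basic, organometallic and oxidative steps, and methanolysis of the acetate in the same flask frees the C5 alcohol.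

Step 4
Reactants: 6 (Z)-6-iodo-7,7-dimethoxyhept-5-en-1-ol
Product: 7 (Z)-6-iodo-7,7-dimethoxyhept-5-enal
Conditions: Dess–Martin periodinane, NaHCO3, CH2Cl2, 0 °C → rt
Reagents that add atoms: none
Why: Dess–Martin oxidation of a primary alcohol under buffered non-aqueous conditions should leave the acetal and the alkenyl iodide untouched.

Step 5
Reactants: 7 (Z)-6-iodo-7,7-dimethoxyhept-5-enal
Product: 8 (Z)-6-iodo-7,7-dimethoxy-2-methylidenehept-5-enal
Conditions: 37% aq. CH2O, pyrrolidine (10 mol%), EtCO2H (10 mol%), i-PrOH, 45 °C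
Reagents that add atoms: formaldehyde, C=O
Why: Amine/acid-catalysed α-methylenation of an aldehyde (Mannich condensation, then β-elimination of the amine) installs C15 as the exo-methylene of a 2-substituted acrolein.

Step 6
Reactants: 9 (R)-2,2-dimethyl-1,3-dioxolane-4-carbaldehyde
Product: 10 (S)-4-ethynyl-2,2-dimethyl-1,3-dioxolane
Conditions: dimethyl (1-diazo-2-oxopropyl)phosphonate, K2CO3, MeOH, 0 °C → rt
Reagents that add atoms: dimethyl (1-diazo-2-oxopropyl)phosphonate (Ohira–Bestmann reagent), CC(=O)C(=[N+]=[N-])P(=O)(OC)OC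
Why: Seyferth–Gilbert homologation with the Ohira–Bestmann reagent converts the aldehyde into the terminal alkyne (C6≡C7) under conditions mild enough to keep the future C8 stereocentre, whose descriptor changes from R to S only through CIP ranking.

Step 7
Reactants: 8 (Z)-6-iodo-7,7-dimethoxy-2-methylidenehept-5-enal; 10 (S)-4-ethynyl-2,2-dimethyl-1,3-dioxolane
Product: 11 (3R,7Z)-1-[(4S)-2,2-dimethyl-1,3-dioxolan-4-yl]-8-iodo-9,9-dimethoxy-4-methylidenenon-7-en-1-yn-3-ol
Conditions: 10 (2.5 equiv), Me2Zn, (S,S)-ProPhenol (10 mol%), Ph3P=O (20 mol%), toluene, 0 °C; then 8; aq. NH4Cl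
Reagents that add atoms: none
Why: Zinc–ProPhenol catalysed asymmetric alkynylation of an enal adds the alkynylzinc from 10 in 1,2-fashion to the Si face of the aldehyde, setting the temporary C5 carbinol (R) under ligand control.

Step 8
Reactants: 11 the propargylic, allylic alcohol from step 7
Product: 12 (1S)-3-[(4S)-2,2-dimethyl-1,3-dioxolan-4-yl]-1-[(2R)-2-[(3Z)-4-iodo-5,5-dimethoxypent-3-en-1-yl]oxiran-2-yl]prop-2-yn-1-ol
Conditions: Ti(OiPr)4 (20 mol%), L-(+)-diisopropyl tartrate (24 mol%), t-BuOOH, 4 Å MS, CH2Cl2, −20 °C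
Reagents that add atoms: tert-butyl hydroperoxide, CC(C)(C)OO
Why: Sharpless asymmetric epoxidation in the matched sense: 11 is the fast-reacting enantiomer for the L-(+)-tartrate catalyst and the only allylic olefin is C4=C15, so the erythro epoxy alcohol with the (R) oxirane carbon C4 should form, and any minor C5 enantiomer is left behind.

Step 9
Reactants: 12 the epoxy propargylic alcohol
Product: 13 (1S,2Z)-3-[(4S)-2,2-dimethyl-1,3-dioxolan-4-yl]-1-[(2R)-2-[(3Z)-4-iodo-5,5-dimethoxypent-3-en-1-yl]oxiran-2-yl]prop-2-en-1-ol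
Conditions: H2 (1 atm), Pd/CaCO3 poisoned with Pb(OAc)2 (Lindlar catalyst), quinoline, EtOAc, rt, stopped after one equivalent of H2
Reagents that add atoms: none
Why: Lindlar semihydrogenation adds H2 syn to the alkyne and should give the Z olefin that the chirality transfer of step 11 requires, the strongly bound alkyne being reduced before the hindered alkenyl iodide or the oxirane can react.

Step 10
Reactants: 13 the Z-allylic epoxy alcohol
Product: 14 (1S,2Z)-3-[(4S)-2,2-dimethyl-1,3-dioxolan-4-yl]-1-[(2R)-2-[(3Z)-4-iodo-5,5-dimethoxypent-3-en-1-yl]oxiran-2-yl]prop-2-en-1-yl acetate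
Conditions: Ac2O, Et3N, DMAP (cat.), CH2Cl2, 0 °C
Reagents that add atoms: acetic anhydride, CC(=O)OC(C)=O
Why: DMAP-catalysed acetylation under non-acidic conditions installs the C11–C12 acetate unit on O5 without disturbing the oxirane.

Step 11
Reactants: 14 the Z-allylic acetate
Product: 17 (3S,4E)-3-[(4S)-2,2-dimethyl-1,3-dioxolan-4-yl]-5-[(2S)-2-[(3Z)-4-iodo-5,5-dimethoxypent-3-en-1-yl]oxiran-2-yl]pent-4-enoic acid, via silyl ketene acetal 15 (not isolated), via trimethylsilyl ester 16 (not isolated)
Conditions: LiN(iPr)2, Me3SiCl/Et3N, THF, −78 °C → 50 °C; pH 5 buffer work-up at 0 °C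
Reagents that add atoms: none
Why: Ireland–Claisen rearrangement: the O-silyl ketene acetal rearranges through a six-membered transition state with the oxiranyl group outside (the alternative is blocked by A(1,3) strain of the Z olefin), so C7–C11 forms suprafacially, the C5 carbinol configuration is relayed to C7 (S), the new C5=C6 olefin is E, and the product is a vinyl oxirane carrying its own carboxyl group (the oxirane carbon is untouched and only its CIP label changes).

Step 12
Reactants: 17 the vinyl oxirane acid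
Product: 18 (4S,5R)-4-[(4S)-2,2-dimethyl-1,3-dioxolan-4-yl]-5-[(1E,5Z)-2-(hydroxymethyl)-6-iodo-7,7-dimethoxyhepta-1,5-dien-1-yl]oxolan-2-one
Conditions: Pd2(dba)3·CHCl3 (2.5 mol%), P(OiPr)3 (15 mol%), THF, 0 °C
Reagents that add atoms: none
Why: Zerovalent palladium coordinates the C5=C6 olefin anti to the allylic C4–O bond and opens the oxirane with inversion to a zwitterionic η3-allylpalladium alkoxide spanning C4–C5–C6; proton transfer from the acid then gives a carboxylate that attacks C6 on the face opposite palladium, forming the O–C6 bond and releasing the catalyst. The closest known reaction type is the Tsuji–Trost 1,4-addition of carboxylic acids to vinyl epoxides, together with palladium-catalysed allylic lactonisation. The γ-lactone closes in a 5-exo mode at the proximal allyl terminus, whereas attack at the quaternary C4 terminus would need a seven-membered ring. The new C6 stereocentre is controlled by the C4 oxirane carbon through double inversion (net retention with 1,3-transposition), which should make C6 R and trans to the C7 substituent fixed in step 11. The C4=C5 geometry follows from ionisation of the s-trans vinyl oxirane conformer, which places the CH2O arm syn on the allyl unit and hence trans to C6, and intramolecular capture should outrun syn/anti exchange, which would need a tertiary σ-palladium species. The step also needs chemoselectivity over insertion into the alkenyl C–I bond, secured by the much faster ionisation of the vinyl oxirane at 0 °C with a weakly donating phosphite ligand and by the absence of any coupling partner for an alkenylpalladium iodide.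

Step 13
Reactants: 18 the hydroxymethyl lactone
Product: 19 (4S,5R)-5-[(1E,5Z)-2-[(tert-butyldiphenylsilyloxy)methyl]-6-iodo-7,7-dimethoxyhepta-1,5-dien-1-yl]-4-[(4S)-2,2-dimethyl-1,3-dioxolan-4-yl]oxolan-2-one
Conditions: t-BuPh2SiCl, imidazole, CH2Cl2, 0 °C → rt
Reagents that add atoms: tert-butyl(chloro)diphenylsilane, CC(C)(C)[Si](Cl)(c1ccccc1)c1ccccc1
Why: Silylation of the primary allylic C15 alcohol gives an ether that should withstand the later enolate, methanolysis, acylation and Swern steps.

Step 14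
Reactants: 19 the silyl-protected lactone
Product: 22 (4S,5R)-5-[(1E,5Z)-2-[(tert-butyldiphenylsilyloxy)methyl]-6-iodo-7,7-dimethoxyhepta-1,5-dien-1-yl]-4-[(4S)-2,2-dimethyl-1,3-dioxolan-4-yl]-3-methylideneoxolan-2-one, via Mannich base 20 (not isolated), via ammonium iodide 21 (not isolated)
Conditions: LiN(SiMe3)2, THF, −78 °C; CH2=NMe2+ I−, −78 °C → rt; MeI, THF/MeOH, rt; aq. NaHCO3, rt
Reagents that add atoms: N,N-dimethylmethyleneiminium iodide (Eschenmoser's salt), C=[N+](C)C.[I-]
Why: α-Methylenation of a γ-lactone by Mannich alkylation of its lithium enolate with Eschenmoser's salt, N-methylation and base-induced β-elimination of trimethylamine installs C13 as the exo-methylene.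

Step 15
Reactants: 22 the α-methylene lactone acetonide
Product: 23 (4R,5R)-5-[(1E,5Z)-2-[(tert-butyldiphenylsilyloxy)methyl]-6-iodo-7,7-dimethoxyhepta-1,5-dien-1-yl]-4-[(1S)-1,2-dihydroxyethyl]-3-methylideneoxolan-2-one
Conditions: PPTS (20 mol%), MeOH, 45 °C
Reagents that add atoms: none
Why: Acid-catalysed transketalisation in methanol removes the terminal acetonide while the C14 dimethyl acetal is simply regenerated in the same medium and the silyl ether is stable; the trans 6,12-lactone should be preferred over translactonisation to O8.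

Step 16
Reactants: 23 the C8,C9 diol
Product: 24 (4R,5R)-5-[(1E,5Z)-2-[(tert-butyldiphenylsilyloxy)methyl]-6-iodo-7,7-dimethoxyhepta-1,5-dien-1-yl]-4-[(1S)-1-hydroxy-2-(triethylsilyloxy)ethyl]-3-methylideneoxolan-2-one
Conditions: Et3SiCl (1.05 equiv), imidazole, CH2Cl2, −40 °C
Reagents that add atoms: chlorotriethylsilane, CC[Si](Cl)(CC)CC
Why: Silylation at low temperature should select the primary C9 hydroxyl over the hindered secondary C8 hydroxyl.

Step 17
Reactants: 24 the C9 triethylsilyl ether; 25 (S)-2-methylbutanoic anhydride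
Product: 26 (1S)-1-[(2R,3S)-2-[(1E,5Z)-2-[(tert-butyldiphenylsilyloxy)methyl]-6-iodo-7,7-dimethoxyhepta-1,5-dien-1-yl]-4-methylidene-5-oxooxolan-3-yl]-2-(triethylsilyloxy)ethyl (2S)-2-methylbutanoate
Conditions: 25, DMAP, Et3N, CH2Cl2, 0 °C → rt
Reagents that add atoms: none
Why: DMAP-catalysed acylation with the enantiopure anhydride places the (S)-2-methylbutanoate on O8 under conditions that should not epimerise the acyl stereocentre.

Step 18
Reactants: 26 the C8 ester
Product: 27 (1S)-1-[(2R,3S)-2-[(1E,5Z)-2-[(tert-butyldiphenylsilyloxy)methyl]-6-iodo-7,7-dimethoxyhepta-1,5-dien-1-yl]-4-methylidene-5-oxooxolan-3-yl]-2-oxoethyl (2S)-2-methylbutanoate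
Conditions: (COCl)2, DMSO, CH2Cl2, −78 → −40 °C; Et3N, −78 → −20 °C
Reagents that add atoms: none
Why: Primary triethylsilyl ethers are oxidised directly to aldehydes under Swern conditions (activated DMSO cleaves the Si–O bond, then the alkoxysulfonium ylide fragments), so C9 is unmasked and oxidised in one operation, and the low temperature guards the α-acyloxy stereocentre.

Step 19
Reactants: 27 the iodo aldehyde
Product: 28 (1(10)E,4E,6R,7S,8S,9S)-15-(tert-butyldiphenylsilyloxy)-9-hydroxy-14,14-dimethoxy-8-[(2S)-2-methylbutanoyloxy]germacra-1(10),4,11(13)-trien-12,6-olide (both ring olefins ring-cis)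
Conditions: CrCl2 (10 equiv), NiCl2 (0.1 equiv), degassed DMSO, rt, 0.003 M, slow addition of 27
Reagents that add atoms: none
Why: Intramolecular Nozaki–Hiyama–Kishi reaction: the nickel-catalysed formation of an alkenylchromium species from the alkenyl iodide proceeds with retention and adds chemoselectively to the aldehyde, closing the ten-membered ring at C9–C10 on a chain pre-organised by two ring-cis olefins and the lactone; the C9 carbinol should form trans to the C8 ester through a transition state with opposed C8–O and C9=O dipoles, which is the least secure stereochemical element of the route.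

Step 20
Reactants: 28 the protected macrocycle
Product: 30 (1(10)E,4E,6R,7S,8S,9S)-9,15-dihydroxy-8-[(2S)-2-methylbutanoyloxy]-14-oxogermacra-1(10),4,11(13)-trien-12,6-olide (CNP0331447.1), via hydroxy acetal 29 (not isolated)
Conditions: HF·pyridine, THF, 0 °C → rt; then H2O, rt
Reagents that add atoms: water, O
Why: Fluoride cleaves the silyl ether and the aqueous acid then hydrolyses the allylic dimethyl acetal to the enal, the acidic medium avoiding acyl migration between O8 and O9.

**Compound list**

1 | hex-5-en-1-yl acetate | CC(=O)OCCCCC=C | starting material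
2 | (E)-but-2-enal (crotonaldehyde) | C/C=C/C=O | starting material
3 | (E)-7-oxohept-5-en-1-yl acetate | CC(=O)OCCCC/C=C/C=O | intermediate
4 | (Z)-6-iodo-7-oxohept-5-en-1-yl acetate | CC(=O)OCCCC/C=C(\I)C=O | intermediate
5 | (Z)-6-iodo-7,7-dimethoxyhept-5-en-1-yl acetate | CC(=O)OCCCC/C=C(\I)C(OC)OC | intermediate (not isolated)
6 | (Z)-6-iodo-7,7-dimethoxyhept-5-en-1-ol | OCCCC/C=C(\I)C(OC)OC | intermediate
7 | (Z)-6-iodo-7,7-dimethoxyhept-5-enal | O=CCCC/C=C(\I)C(OC)OC | intermediate
8 | (Z)-6-iodo-7,7-dimethoxy-2-methylidenehept-5-enal | O=CC(=C)CC/C=C(\I)C(OC)OC | intermediate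
9 | (R)-2,2-dimethyl-1,3-dioxolane-4-carbaldehyde | O=C[C@@H]1OC(C)(C)OC1 | starting material
10 | (S)-4-ethynyl-2,2-dimethyl-1,3-dioxolane | C#C[C@@H]1OC(C)(C)OC1 | intermediate
11 | (3R,7Z)-1-[(4S)-2,2-dimethyl-1,3-dioxolan-4-yl]-8-iodo-9,9-dimethoxy-4-methylidenenon-7-en-1-yn-3-ol | C=C(CC/C=C(\I)C(OC)OC)[C@@H](O)C#C[C@@H]1OC(C)(C)OC1 | intermediate
12 | (1S)-3-[(4S)-2,2-dimethyl-1,3-dioxolan-4-yl]-1-[(2R)-2-[(3Z)-4-iodo-5,5-dimethoxypent-3-en-1-yl]oxiran-2-yl]prop-2-yn-1-ol | C1O[C@@]1(CC/C=C(\I)C(OC)OC)[C@@H](O)C#C[C@@H]2OC(C)(C)OC2 | intermediate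
13 | (1S,2Z)-3-[(4S)-2,2-dimethyl-1,3-dioxolan-4-yl]-1-[(2R)-2-[(3Z)-4-iodo-5,5-dimethoxypent-3-en-1-yl]oxiran-2-yl]prop-2-en-1-ol | C1O[C@@]1(CC/C=C(\I)C(OC)OC)[C@@H](O)/C=C\[C@@H]2OC(C)(C)OC2 | intermediate
14 | acetate of 13 | C1O[C@@]1(CC/C=C(\I)C(OC)OC)[C@@H](OC(C)=O)/C=C\[C@@H]2OC(C)(C)OC2 | intermediate
15 | O-trimethylsilyl ketene acetal of 14 | C1O[C@@]1(CC/C=C(\I)C(OC)OC)[C@@H](OC(=C)O[Si](C)(C)C)/C=C\[C@@H]2OC(C)(C)OC2 | intermediate (not isolated)
16 | trimethylsilyl ester of 17 | C[Si](C)(C)OC(=O)C[C@@H](/C=C/[C@@]1(CC/C=C(\I)C(OC)OC)CO1)[C@@H]2OC(C)(C)OC2 | intermediate (not isolated)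
17 | (3S,4E)-3-[(4S)-2,2-dimethyl-1,3-dioxolan-4-yl]-5-[(2S)-2-[(3Z)-4-iodo-5,5-dimethoxypent-3-en-1-yl]oxiran-2-yl]pent-4-enoic acid | OC(=O)C[C@@H](/C=C/[C@@]1(CC/C=C(\I)C(OC)OC)CO1)[C@@H]2OC(C)(C)OC2 | intermediate
18 | (4S,5R)-4-[(4S)-2,2-dimethyl-1,3-dioxolan-4-yl]-5-[(1E,5Z)-2-(hydroxymethyl)-6-iodo-7,7-dimethoxyhepta-1,5-dien-1-yl]oxolan-2-one | C1C(=O)O[C@H](/C=C(/CO)CC/C=C(\I)C(OC)OC)[C@H]1[C@@H]2OC(C)(C)OC2 | intermediate
19 | tert-butyldiphenylsilyl ether of 18 at O15 | C1C(=O)O[C@H](/C=C(/CO[Si](c2ccccc2)(c2ccccc2)C(C)(C)C)CC/C=C(\I)C(OC)OC)[C@H]1[C@@H]3OC(C)(C)OC3 | intermediate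
20 | (3R,4S,5R)-3-[(dimethylamino)methyl] derivative of 19 (C11 epimer inconsequential) | CN(C)C[C@@H]1C(=O)O[C@H](/C=C(/CO[Si](c2ccccc2)(c2ccccc2)C(C)(C)C)CC/C=C(\I)C(OC)OC)[C@H]1[C@@H]3OC(C)(C)OC3 | intermediate (not isolated)
21 | trimethylammonium iodide from N-methylation of 20 | C[N+](C)(C)C[C@@H]1C(=O)O[C@H](/C=C(/CO[Si](c2ccccc2)(c2ccccc2)C(C)(C)C)CC/C=C(\I)C(OC)OC)[C@H]1[C@@H]3OC(C)(C)OC3.[I-] | intermediate (not isolated)
22 | (4S,5R)-5-[(1E,5Z)-2-[(tert-butyldiphenylsilyloxy)methyl]-6-iodo-7,7-dimethoxyhepta-1,5-dien-1-yl]-4-[(4S)-2,2-dimethyl-1,3-dioxolan-4-yl]-3-methylideneoxolan-2-one | C=C1C(=O)O[C@H](/C=C(/CO[Si](c2ccccc2)(c2ccccc2)C(C)(C)C)CC/C=C(\I)C(OC)OC)[C@H]1[C@@H]3OC(C)(C)OC3 | intermediate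
23 | (4R,5R)-5-[(1E,5Z)-2-[(tert-butyldiphenylsilyloxy)methyl]-6-iodo-7,7-dimethoxyhepta-1,5-dien-1-yl]-4-[(1S)-1,2-dihydroxyethyl]-3-methylideneoxolan-2-one | C=C1C(=O)O[C@H](/C=C(/CO[Si](c2ccccc2)(c2ccccc2)C(C)(C)C)CC/C=C(\I)C(OC)OC)[C@H]1[C@H](O)CO | intermediate
24 | C9 triethylsilyl ether of 23 | C=C1C(=O)O[C@H](/C=C(/CO[Si](c2ccccc2)(c2ccccc2)C(C)(C)C)CC/C=C(\I)C(OC)OC)[C@H]1[C@H](O)CO[Si](CC)(CC)CC | intermediate
25 | (S)-2-methylbutanoic anhydride | CC[C@H](C)C(=O)OC(=O)[C@@H](C)CC | starting material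
26 | (1S)-1-[(2R,3S)-2-[(1E,5Z)-2-[(tert-butyldiphenylsilyloxy)methyl]-6-iodo-7,7-dimethoxyhepta-1,5-dien-1-yl]-4-methylidene-5-oxooxolan-3-yl]-2-(triethylsilyloxy)ethyl (2S)-2-methylbutanoate | C=C1C(=O)O[C@H](/C=C(/CO[Si](c2ccccc2)(c2ccccc2)C(C)(C)C)CC/C=C(\I)C(OC)OC)[C@H]1[C@H](OC(=O)[C@@H](C)CC)CO[Si](CC)(CC)CC | intermediate
27 | (1S)-1-[(2R,3S)-2-[(1E,5Z)-2-[(tert-butyldiphenylsilyloxy)methyl]-6-iodo-7,7-dimethoxyhepta-1,5-dien-1-yl]-4-methylidene-5-oxooxolan-3-yl]-2-oxoethyl (2S)-2-methylbutanoate | C=C1C(=O)O[C@H](/C=C(/CO[Si](c2ccccc2)(c2ccccc2)C(C)(C)C)CC/C=C(\I)C(OC)OC)[C@H]1[C@H](OC(=O)[C@@H](C)CC)C=O | intermediate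
28 | (1(10)E,4E,6R,7S,8S,9S)-15-(tert-butyldiphenylsilyloxy)-9-hydroxy-14,14-dimethoxy-8-[(2S)-2-methylbutanoyloxy]germacra-1(10),4,11(13)-trien-12,6-olide | C=C1C(=O)O[C@@H]2/C=C(/CO[Si](c3ccccc3)(c3ccccc3)C(C)(C)C)CC/C=C(/C(OC)OC)[C@H](O)[C@@H](OC(=O)[C@@H](C)CC)[C@@H]12 | intermediate
29 | (1(10)E,4E,6R,7S,8S,9S)-9,15-dihydroxy-14,14-dimethoxy-8-[(2S)-2-methylbutanoyloxy]germacra-1(10),4,11(13)-trien-12,6-olide | C=C1C(=O)O[C@@H]2/C=C(/CO)CC/C=C(/C(OC)OC)[C@H](O)[C@@H](OC(=O)[C@@H](C)CC)[C@@H]12 | intermediate (not isolated)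
30 | (1(10)E,4E,6R,7S,8S,9S)-9,15-dihydroxy-8-[(2S)-2-methylbutanoyloxy]-14-oxogermacra-1(10),4,11(13)-trien-12,6-olide (CNP0331447.1) | C=C1C(=O)O[C@@H]2/C=C(/CO)CC/C=C(/C=O)[C@H](O)[C@@H](OC(=O)[C@@H](C)CC)[C@@H]12 | target

**Step count**

Total: 20 steps. Longest linear sequence: 19 steps (steps 1–5, then 7–20); step 6 is a one-step branch.

**Steps most likely to fail**

1. Step 12. Zerovalent palladium may insert into the alkenyl C–I bond instead of ionising the vinyl oxirane, or syn/anti exchange of the allyl intermediate may erode the C4=C5 geometry and the C4-to-C6 chirality transfer. Fallback: setting out from 17 and returning at 18, the palladium catalyst is replaced by a Brønsted acid (camphorsulfonic acid, 5 mol%, CH2Cl2, −40 °C). Protonation of the oxirane opens the tertiary allylic C4–O bond from the same s-trans conformer, and the carboxyl group captures the allyl cation at C6 in a 5-exo SN2′-type lactonisation. The trans relationship at C6/C7 then rests on the C7 substituent alone. This fallback makes no new compound (F0).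

2. Step 19. Facial selectivity at the C9 aldehyde may be poor or reversed, since it is set only by the conformation of the closing ring, and oligomerisation may compete with ring closure. Fallback: setting out from the crude macrocyclisation product (28 with its C9 epimer), the allylic alcohol is oxidised with Dess–Martin periodinane to the C9 ketone, (1(10)Z,4E,6R,7S,8S)-15-(tert-butyldiphenylsilyloxy)-14,14-dimethoxy-8-[(2S)-2-methylbutanoyloxy]-9-oxogermacra-1(10),4,11(13)-trien-12,6-olide F1. A reagent-controlled Corey–Bakshi–Shibata reduction (the oxazaborolidine enantiomer that delivers hydride to the Re face of C9, catecholborane, toluene, −78 °C) then returns to 28.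

3. Step 9. Hydrogenolysis of the alkenyl C–I bond on the palladium surface, or over-reduction of the Z olefin, may accompany the semihydrogenation. Fallback: setting out from 12 and returning at 13, the alkyne is reduced without metal or hydrogen gas by diimide generated in situ (2-nitrobenzenesulfonylhydrazide, Et3N, THF/i-PrOH, rt). Diimide transfers H2 in a concerted syn fashion and does not touch carbon–iodine bonds or the oxirane, and the hindered Z olefin formed should be reduced further only slowly. This fallback makes no new compound (F0).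

**Further compounds**

F0 | step 12 | none | none
F1 | step 19 | (1(10)Z,4E,6R,7S,8S)-15-(tert-butyldiphenylsilyloxy)-14,14-dimethoxy-8-[(2S)-2-methylbutanoyloxy]-9-oxogermacra-1(10),4,11(13)-trien-12,6-olide | C=C1C(=O)O[C@@H]2/C=C(/CO[Si](c3ccccc3)(c3ccccc3)C(C)(C)C)CC/C=C(/C(OC)OC)C(=O)[C@@H](OC(=O)[C@@H](C)CC)[C@@H]12
F0 | step 9 | none | none
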